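**Retrosynthetic overview**

1. Feature: ring A is a phloroglucinol with oxygen on C5, C7 and C8a, the acyl carbon C4 on C4a and the prenyl group on C6 between O5 and O7. This is the pattern of a folded C4a–C8a–C8–C7–C6–C5 poly-β-carbonyl chain, and if O1 already sits on C8a when the chain closes, the prenyl carbon can only become C6, not C8.
2. Target ⇐ removal of the O3 allyl group (through its propenyl ether) and of two methoxymethyl (MOM) ethers ⇐ ring A closed by intramolecular Claisen condensation (C4a–C5 bond) of a ring C 2,3-dihydropyran-4-one carrying CH2–CO–CH(prenyl)–CO2Me on C8a.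
3. Ring C (O1–C8a bond) ⇐ acid cyclodehydration of a 5-hydroxy-1,3-diketone; C4–C4a bond ⇐ acylation of the trianion of methyl 2-prenyl-3,5-dioxohexanoate by a Weinreb amide.
4. C2–C3 bond and both stereocentres ⇐ anti-selective glycolate aldol of an N-(allyloxyacetyl)oxazolidinethione with the ring B aldehyde; that aldehyde ⇐ resorcinol by MOM protection and two directed lithiations (geranylation, then formylation).
5. Ring order: ring B (from resorcinol) → ring C (step 11) → ring A (step 12).

Key step: step 12

Assumption: the titanium glycolate aldol is taken to follow its usual open transition-state model (enolate face opposite the benzyl group of the auxiliary); the prenyl-bearing carbon of the β-keto ester chain is carried as an epimer mixture, drawn in the keto form, and becomes aromatic C6 in the key step.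

**Route**

Step 1
Reactants: 1 resorcinol
Product: 2 1,3-bis(methoxymethoxy)benzene
Conditions: NaH (2.4 equiv), DMF, 0 °C; MOMCl (2.3 equiv), 0 → 23 °C
Reagents that add atoms: chloromethyl methyl ether, COCCl
Why: Williamson-type O-alkylation of the bis-phenoxide should give the base-stable bis-acetal, whose two oxygens later direct ortho-lithiation.

Step 2
Reactants: 2 1,3-bis(methoxymethoxy)benzene; 3 geranyl bromide
Product: 5 2-[(2E)-3,7-dimethylocta-2,6-dienyl]-1,3-bis(methoxymethoxy)benzene, via 2-lithio arene 4 (not isolated)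
Conditions: n-BuLi (1.1 equiv), THF, 0 °C; CuI (10 mol %), then 3, −78 → 23 °C
Reagents that add atoms: none
Why: Directed ortho-metalation should occur at C2 under the cooperative direction of both MOM ethers, and copper-catalysed allylic substitution at the primary carbon of geranyl bromide should keep the E geometry.

Step 3
Reactants: 5 2-geranyl-1,3-bis(methoxymethoxy)benzene
Product: 7 3-[(2E)-3,7-dimethylocta-2,6-dienyl]-2,4-bis(methoxymethoxy)benzaldehyde, via aryllithium 6 (not isolated)
Conditions: n-BuLi (1.2 equiv), TMEDA, THF, 0 °C; DMF, 0 → 23 °C; H2O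
Reagents that add atoms: N,N-dimethylformamide, CN(C)C=O
Why: A second directed ortho-metalation next to one MOM ether (the two open ortho positions are equivalent by symmetry) followed by formylation with DMF should give the single aldehyde.

Step 4
Reactants: 8 (allyloxy)acetic acid; 9 (S)-4-benzyl-1,3-oxazolidine-2-thione
Product: 11 (S)-3-[(allyloxy)acetyl]-4-benzyl-1,3-oxazolidine-2-thione, via allyloxyacetyl chloride 10 (not isolated)
Conditions: (COCl)2, DMF (cat.), CH2Cl2, 0 → 23 °C, concentrate; then 9, Et3N, CH2Cl2, 0 °C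
Reagents that add atoms: none
Why: N-acylation of the oxazolidinethione by the acid chloride made in the flask is a standard way to load a glycolate on this auxiliary.

Step 5
Reactants: 11 N-(allyloxyacetyl)oxazolidinethione; 7 ring B aldehyde
Product: 13 (S)-3-[(2R,3R)-2-(allyloxy)-3-[3-geranyl-2,4-bis(methoxymethoxy)phenyl]-3-hydroxypropanoyl]-4-benzyl-1,3-oxazolidine-2-thione, via trichlorotitanium Z-enolate 12 (not isolated)
Conditions: 11 (1.5 equiv), TiCl4 (1.6 equiv), i-Pr2NEt (1.7 equiv), CH2Cl2, −78 °C; then 7 (1.0 equiv) premixed with TiCl4 (2.0 equiv), −78 °C; aq NH4Cl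
Reagents that add atoms: none
Why: In this anti-selective titanium glycolate aldol (Crimmins aldol) the chelated Z-enolate should add through an open transition state to the TiCl4-bound aldehyde from the face opposite the benzyl group, so the (S)-auxiliary sets C3 as R and the open transition state sets the carbinol C2 as R, anti to it.

Step 6
Reactants: 13 anti-aldol adduct
Product: 14 (2R,3R)-2-(allyloxy)-3-[3-geranyl-2,4-bis(methoxymethoxy)phenyl]-3-hydroxy-N-methoxy-N-methylpropanamide
Conditions: MeONHMe·HCl (3 equiv), imidazole (5 equiv), CH2Cl2, 23 °C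
Reagents that add atoms: N,O-dimethylhydroxylamine hydrochloride, CNOC.Cl
Why: The N-acyl oxazolidinethione is an activated amide, so direct aminolysis (acyl transfer) should give the Weinreb amide without epimerization and release the auxiliary for reuse.

Step 7
Reactants: 14 hydroxy Weinreb amide
Product: 15 (2R,3R)-2-(allyloxy)-3-[3-geranyl-2,4-bis(methoxymethoxy)phenyl]-N-methoxy-N-methyl-3-(triethylsilyloxy)propanamide
Conditions: Et3SiCl, imidazole, DMF, 0 → 23 °C
Reagents that add atoms: chlorotriethylsilane, CC[Si](Cl)(CC)CC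
Why: Silylation of the secondary benzylic alcohol should prevent alkoxide formation and retro-aldol cleavage in step 10, and the triethylsilyl ether is cleaved by the mild acid of step 11.

Step 8
Reactants: 16 methyl acetoacetate; 17 prenyl bromide
Product: 18 methyl 2-acetyl-5-methylhex-4-enoate
Conditions: 16 (1.5 equiv), K2CO3, acetone, reflux
Reagents that add atoms: none
Why: The acetoacetic ester alkylation should give C-monoalkylation at the doubly activated carbon, with excess ester limiting dialkylation.

Step 9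
Reactants: 18 methyl 2-prenylacetoacetate; 19 N-methoxy-N-methylacetamide
Product: 21 methyl 2-(3-methylbut-2-enyl)-3,5-dioxohexanoate, via dilithium dianion 20 (not isolated)
Conditions: LiN(i-Pr)2 (2.2 equiv), THF, −78 → 0 °C; 19, −78 → 0 °C; 1 M HCl, 0 °C
Reagents that add atoms: none
Why: The Weiler dianion should react at its terminal carbon, and acylation by a Weinreb amide stops at the chelated tetrahedral intermediate, so the more acidic product does not quench the dianion.

Step 10
Reactants: 21 prenylated diketo ester; 15 silylated Weinreb amide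
Product: 23 methyl (8R,9R)-8-(allyloxy)-9-[3-geranyl-2,4-bis(methoxymethoxy)phenyl]-2-(3-methylbut-2-enyl)-3,5,7-trioxo-9-(triethylsilyloxy)nonanoate, via trilithium trianion 22 (not isolated)
Conditions: 21 (2.2 equiv), LiN(i-Pr)2 (6.6 equiv), THF, −78 → 0 °C; then 15 (1.0 equiv), −78 → −20 °C; AcOH, −78 °C
Reagents that add atoms: none
Why: In this polyanion acylation the terminal methyl-derived carbanion of the trianion is its most basic and nucleophilic site and should add to the Weinreb amide to form the C4–C4a bond, the chelated tetrahedral intermediate surviving until the cold acidic quench.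

Step 11
Reactants: 23 silylated triketo ester
Product: 25 methyl 4-[(2R,3R)-3-(allyloxy)-2-[3-geranyl-2,4-bis(methoxymethoxy)phenyl]-4-oxo-3,4-dihydro-2H-pyran-6-yl]-2-(3-methylbut-2-enyl)-3-oxobutanoate, via hydroxy triketo ester 24 (not isolated)
Conditions: TsOH·H2O (0.3 equiv), THF/H2O (20:1), 0 → 23 °C
Reagents that add atoms: none
Why: Acid should cleave the silyl ether, after which the C2 hydroxyl adds to the C8a carbonyl (the only six-membered hemiketal available) and dehydration gives the vinylogous ester; the C2–O and C3–O bonds are not broken, so the trans 2R,3R arrangement is kept, and the O3 allyl ether blocks furanone formation.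

Step 12
Reactants: 25 pyranone β-keto ester
Product: 27 (2R,3R)-3-(allyloxy)-2-[3-geranyl-2,4-bis(methoxymethoxy)phenyl]-5,7-dihydroxy-6-(3-methylbut-2-enyl)chroman-4-one, via chromene-4,5,7-trione 26 (not isolated)
Conditions: LiN(SiMe3)2 (2.5 equiv), THF, −78 → 23 °C; AcOH, 0 °C
Reagents that add atoms: none
Why: The base should remove the C6–H of the β-keto ester and one C8–H, giving a dianion whose C8–C8a–C4a–C4–O part is a dienolate; its C4a carbon adds to the ester carbon C5, methoxide leaves, and loss of the now triply activated C4a–H with enolization of the C5 and C7 carbonyls gives the aromatic 5,7-diolate. The closest known reaction is the Claisen (Dieckmann-type) cyclization of 3,5,7-triketo esters and of pyranone-masked polyketo esters to acylphloroglucinols and 5,7-dihydroxychromones. Ring A closes in a 6-(enolexo)-exo-trig mode. No stereocentre is formed: the C6 epimers converge on aromatization, and C2 and C3 should be untouched because O4 already carries enolate charge, which leaves C3–H non-acidic and suppresses β-elimination of O1, trans being the more stable arrangement in any case. The selectivity needed is Claisen attack (C4a on C5) over aldol attack (C6 on C4) and over lactonization; it is secured because C4 is a vinylogous ester/enolate carbon and not an electrophile, O1 is tied up in ring C, and attack from C8 would give a four-membered ring. Because O1 is bonded to C8a before ring A exists, the prenyl group must end at C6.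

Step 13
Reactants: 27 protected dihydroflavonol
Product: 29 (2R,3R)-2-[3-[(2E)-3,7-dimethylocta-2,6-dienyl]-2,4-dihydroxyphenyl]-3,5,7-trihydroxy-6-(3-methylbut-2-enyl)chroman-4-one, via E-propenyl ether 28 (not isolated)
Conditions: [Ir(cod)(PMePh2)2]PF6 (5 mol %, activated with H2, then Ar), THF, 23 °C; then 3 M aq HCl/MeOH (1:4), 23 → 40 °C
Reagents that add atoms: none
Why: Iridium hydride-catalysed isomerization should convert the allyl ether into the propenyl ether while leaving the trisubstituted prenyl and geranyl alkenes alone, and dilute acid should then hydrolyse the enol ether and cleave both MOM acetals without touching C3, the trans arrangement being the thermodynamic one at C2.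

**Compound list**

1 | resorcinol | Oc1cccc(O)c1 | starting material
2 | 1,3-bis(methoxymethoxy)benzene | COCOc1cccc(OCOC)c1 | intermediate
3 | geranyl bromide | CC(C)=CCC/C(C)=C/CBr | starting material
4 | 2-lithio-1,3-bis(methoxymethoxy)benzene | [Li]c1c(OCOC)cccc1OCOC | intermediate
5 | 2-[(2E)-3,7-dimethylocta-2,6-dienyl]-1,3-bis(methoxymethoxy)benzene | CC(C)=CCC/C(C)=C/Cc1c(OCOC)cccc1OCOC | intermediate
6 | [3-geranyl-2,4-bis(methoxymethoxy)phenyl]lithium | CC(C)=CCC/C(C)=C/Cc1c(OCOC)ccc([Li])c1OCOC | intermediate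
7 | 3-geranyl-2,4-bis(methoxymethoxy)benzaldehyde | CC(C)=CCC/C(C)=C/Cc1c(OCOC)ccc(C=O)c1OCOC | intermediate
8 | (allyloxy)acetic acid | OC(=O)COCC=C | starting material
9 | (S)-4-benzyl-1,3-oxazolidine-2-thione | S=C1N[C@@H](Cc2ccccc2)CO1 | starting material
10 | (allyloxy)acetyl chloride | ClC(=O)COCC=C | intermediate
11 | (S)-3-[(allyloxy)acetyl]-4-benzyl-1,3-oxazolidine-2-thione | C=CCOCC(=O)N1C(=S)OC[C@@H]1Cc1ccccc1 | intermediate
12 | trichlorotitanium (Z)-enolate of 11 | C=CCO/C=C(\O[Ti](Cl)(Cl)Cl)N1C(=S)OC[C@@H]1Cc1ccccc1 | intermediate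
13 | (S)-3-[(2R,3R)-2-(allyloxy)-3-aryl-3-hydroxypropanoyl]-4-benzyl-1,3-oxazolidine-2-thione (aryl = 3-geranyl-2,4-bis(methoxymethoxy)phenyl) | CC(C)=CCC/C(C)=C/Cc1c(OCOC)ccc([C@@H](O)[C@@H](OCC=C)C(=O)N2C(=S)OC[C@@H]2Cc2ccccc2)c1OCOC | intermediate
14 | (2R,3R)-2-(allyloxy)-3-aryl-3-hydroxy-N-methoxy-N-methylpropanamide | CC(C)=CCC/C(C)=C/Cc1c(OCOC)ccc([C@@H](O)[C@@H](OCC=C)C(=O)N(C)OC)c1OCOC | intermediate
15 | (2R,3R)-2-(allyloxy)-3-aryl-N-methoxy-N-methyl-3-(triethylsilyloxy)propanamide | CC(C)=CCC/C(C)=C/Cc1c(OCOC)ccc([C@@H](O[Si](CC)(CC)CC)[C@@H](OCC=C)C(=O)N(C)OC)c1OCOC | intermediate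
16 | methyl acetoacetate | COC(=O)CC(C)=O | starting material
17 | prenyl bromide | CC(C)=CCBr | starting material
18 | methyl 2-acetyl-5-methylhex-4-enoate | COC(=O)C(CC=C(C)C)C(C)=O | intermediate
19 | N-methoxy-N-methylacetamide | CC(=O)N(C)OC | starting material
20 | dilithium dianion of 18 | [Li+].[Li+].C=C([O-])C(CC=C(C)C)=C([O-])OC | intermediate
21 | methyl 2-(3-methylbut-2-enyl)-3,5-dioxohexanoate | COC(=O)C(CC=C(C)C)C(=O)CC(C)=O | intermediate
22 | trilithium trianion of 21 | [Li+].[Li+].[Li+].C=C([O-])C=C([O-])C(CC=C(C)C)=C([O-])OC | intermediate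
23 | methyl (8R,9R)-8-(allyloxy)-9-aryl-2-(3-methylbut-2-enyl)-3,5,7-trioxo-9-(triethylsilyloxy)nonanoate | CC(C)=CCC/C(C)=C/Cc1c(OCOC)ccc([C@@H](O[Si](CC)(CC)CC)[C@@H](OCC=C)C(=O)CC(=O)CC(=O)C(CC=C(C)C)C(=O)OC)c1OCOC | intermediate
24 | methyl (8R,9R)-8-(allyloxy)-9-aryl-9-hydroxy-2-(3-methylbut-2-enyl)-3,5,7-trioxononanoate | CC(C)=CCC/C(C)=C/Cc1c(OCOC)ccc([C@@H](O)[C@@H](OCC=C)C(=O)CC(=O)CC(=O)C(CC=C(C)C)C(=O)OC)c1OCOC | intermediate
25 | methyl 4-[(2R,3R)-3-(allyloxy)-2-aryl-4-oxo-3,4-dihydro-2H-pyran-6-yl]-2-(3-methylbut-2-enyl)-3-oxobutanoate | CC(C)=CCC/C(C)=C/Cc1c(OCOC)ccc([C@H]2OC(CC(=O)C(CC=C(C)C)C(=O)OC)=CC(=O)[C@@H]2OCC=C)c1OCOC | intermediate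
26 | (2R,3R)-3-(allyloxy)-2-aryl-6-(3-methylbut-2-enyl)-2,3,6,8-tetrahydro-4H-chromene-4,5,7-trione | CC(C)=CCC/C(C)=C/Cc1c(OCOC)ccc([C@H]2OC3=C(C(=O)C(CC=C(C)C)C(=O)C3)C(=O)[C@@H]2OCC=C)c1OCOC | intermediate
27 | (2R,3R)-3-(allyloxy)-2-aryl-5,7-dihydroxy-6-(3-methylbut-2-enyl)chroman-4-one | CC(C)=CCC/C(C)=C/Cc1c(OCOC)ccc([C@H]2Oc3cc(O)c(CC=C(C)C)c(O)c3C(=O)[C@@H]2OCC=C)c1OCOC | intermediate
28 | (2R,3R)-2-aryl-5,7-dihydroxy-6-(3-methylbut-2-enyl)-3-[(E)-prop-1-enyloxy]chroman-4-one | CC(C)=CCC/C(C)=C/Cc1c(OCOC)ccc([C@H]2Oc3cc(O)c(CC=C(C)C)c(O)c3C(=O)[C@@H]2O/C=C/C)c1OCOC | intermediate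
29 | (2R,3R)-2-[3-geranyl-2,4-dihydroxyphenyl]-3,5,7-trihydroxy-6-(3-methylbut-2-enyl)chroman-4-one | CC(C)=CCC/C(C)=C/Cc1c(O)ccc([C@H]2Oc3cc(O)c(CC=C(C)C)c(O)c3C(=O)[C@@H]2O)c1O | target

**Step count and risks**

Total: 13 steps. Longest linear sequence: 10 steps (1, 2, 3, 5, 6, 7, 10, 11, 12, 13, from resorcinol).

Steps most likely to fail:

1. Step 12. The doubly deprotonated chain may be too stabilized for C4a to add to the ester carbon, so that ring A does not close. Forcing the reaction could lead to deprotonation at C3, followed by β-elimination of O1 with loss of the C2/C3 configuration or a [2,3]-shift of the allyl ether.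
Fallback (sets out from 15, 17 and 19, returns at 27): the acyl carbon is made more electrophilic instead of the nucleophile stronger, by carrying a thioester through the same sequence. Commercial S-tert-butyl 3-oxobutanethioate is prenylated with 17 (K2CO3, acetone) to S-tert-butyl 2-acetyl-5-methylhex-4-enethioate F1. Its dilithium dianion is acylated with 19 to S-tert-butyl 2-(3-methylbut-2-enyl)-3,5-dioxohexanethioate F2. The trilithium trianion of F2 is acylated with 15 to the silylated triketo thioester F3, and TsOH in wet THF closes ring C to the pyranone thioester F4. AgOCOCF3 with Et3N in THF at 0 → 23 °C then activates the acyl group through sulfur, so that C4a of the singly deprotonated vinylogous ester is acylated without a dianion, and enolization gives 27.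

2. Step 5. The excess TiCl4 may cleave an aryl MOM ether or ionize the electron-rich benzylic titanium alkoxide, and the hindered, electron-rich aldehyde may give poor anti/syn or facial selectivity.
Fallback (sets out from 7 and 8, returns at 14): a chiral Lewis acid-mediated Mukaiyama aldol replaces the auxiliary-bound titanium enolate. Chloride 10 (from 8) with ethanethiol and Et3N gives S-ethyl 2-(allyloxy)ethanethioate F5. LiN(i-Pr)2 then Me3SiCl at −78 °C gives the (Z)-trimethylsilyl ketene S,O-acetal F6. Addition to 7 mediated by Sn(OTf)2, a proline-derived chiral diamine (the enantiomer that gives the 2R,3R adduct) and Bu2Sn(OAc)2 in CH2Cl2 at −78 °C gives the anti thioester S-ethyl (2R,3R)-2-(allyloxy)-3-aryl-3-hydroxypropanethioate F7. MeONHMe·HCl with i-PrMgCl in THF at −20 °C converts F7 into 14.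

3. Step 10. The trianion may act as a base towards the α-hydrogen of the amide (enolization, then β-elimination of the silyloxy group) instead of adding; the trilithium species may form incompletely; and the polyketo chain may cyclize on work-up.
Fallback (sets out from 15 and 22, returns at 23): an aldol addition followed by oxidation replaces the acylation. i-Bu2AlH in THF at −78 °C reduces 15 to (2R,3R)-2-(allyloxy)-3-aryl-3-(triethylsilyloxy)propanal F8. Trianion 22 adds to F8 at −78 °C, where addition to an aldehyde outruns proton transfer, to give the 7-hydroxy-3,5-dioxo ester F9 as a mixture of carbinol epimers. Dess–Martin periodinane (NaHCO3, CH2Cl2) oxidizes the new carbinol to give 23.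

**Further compounds**

F1 | step 12 | S-tert-butyl 2-acetyl-5-methylhex-4-enethioate | CC(=O)C(CC=C(C)C)C(=O)SC(C)(C)C
F2 | step 12 | S-tert-butyl 2-(3-methylbut-2-enyl)-3,5-dioxohexanethioate | CC(=O)CC(=O)C(CC=C(C)C)C(=O)SC(C)(C)C
F3 | step 12 | S-tert-butyl (8R,9R)-8-(allyloxy)-9-aryl-2-(3-methylbut-2-enyl)-3,5,7-trioxo-9-(triethylsilyloxy)nonanethioate | CC(C)=CCC/C(C)=C/Cc1c(OCOC)ccc([C@@H](O[Si](CC)(CC)CC)[C@@H](OCC=C)C(=O)CC(=O)CC(=O)C(CC=C(C)C)C(=O)SC(C)(C)C)c1OCOC
F4 | step 12 | S-tert-butyl 4-[(2R,3R)-3-(allyloxy)-2-aryl-4-oxo-3,4-dihydro-2H-pyran-6-yl]-2-(3-methylbut-2-enyl)-3-oxobutanethioate | CC(C)=CCC/C(C)=C/Cc1c(OCOC)ccc([C@H]2OC(CC(=O)C(CC=C(C)C)C(=O)SC(C)(C)C)=CC(=O)[C@@H]2OCC=C)c1OCOC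
F5 | step 5 | S-ethyl 2-(allyloxy)ethanethioate | CCSC(=O)COCC=C
F6 | step 5 | (Z)-2-(allyloxy)-1-(ethylthio)-1-(trimethylsilyloxy)ethene | C=CCO/C=C(\SCC)O[Si](C)(C)C
F7 | step 5 | S-ethyl (2R,3R)-2-(allyloxy)-3-[3-geranyl-2,4-bis(methoxymethoxy)phenyl]-3-hydroxypropanethioate | CC(C)=CCC/C(C)=C/Cc1c(OCOC)ccc([C@@H](O)[C@@H](OCC=C)C(=O)SCC)c1OCOC
F8 | step 10 | (2R,3R)-2-(allyloxy)-3-[3-geranyl-2,4-bis(methoxymethoxy)phenyl]-3-(triethylsilyloxy)propanal | CC(C)=CCC/C(C)=C/Cc1c(OCOC)ccc([C@@H](O[Si](CC)(CC)CC)[C@@H](OCC=C)C=O)c1OCOC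
F9 | step 10 | methyl (8S,9R)-8-(allyloxy)-9-aryl-7-hydroxy-2-(3-methylbut-2-enyl)-3,5-dioxo-9-(triethylsilyloxy)nonanoate | CC(C)=CCC/C(C)=C/Cc1c(OCOC)ccc([C@@H](O[Si](CC)(CC)CC)[C@@H](OCC=C)C(O)CC(=O)CC(=O)C(CC=C(C)C)C(=O)OC)c1OCOC
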